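The strategy rests on cutting the saturated three-carbon tether between C3 of the 5,8-dihydroxyisochroman-1-one ring and the ester-bearing carbinol carbon, at the bond joining its second and third CH2 groups counted from C3. Because both carbons are unfunctionalised primary centres, each is traced to a carboxylic acid one carbon longer, and a nickel-electrocatalytic doubly decarboxylative coupling of the two N-acyloxyphthalimides joins the complete lactone half to the complete mevalonate half in one operation. The precursors are a propanoic acid ester on C3 of the silyl-protected lactone and the redox-active ester of an O-acylated (S)-3-hydroxybutanoic acid; all three stereocentres arrive preformed and lie outside the radical carbons.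

Key step: step 11

Remark: (R)-2-(but-3-en-1-yl)oxirane, (R)-mevalonolactone and benzyl (3S)-3-hydroxybutanoate are taken as purchasable single enantiomers.

Step 1
Reactants: 1 2,5-dimethoxybenzoyl chloride
Product: 2 N,N-diethyl-2,5-dimethoxybenzamide
Conditions: Et2NH (2.5 equiv), CH2Cl2, 0 °C to rt
Reagents that add atoms: diethylamine CCNCC
Why: Acylation of a secondary amine by an acid chloride (Schotten–Baumann-type amide formation) should be clean, the excess amine taking up HCl, and installs the tertiary amide needed as directing group.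

Step 2
Reactants: 2 N,N-diethyl-2,5-dimethoxybenzamide; 3 (R)-2-(but-3-en-1-yl)oxirane
Product: 6 (3R)-3-(but-3-en-1-yl)-5,8-dimethoxyisochroman-1-one, via aryllithium 4 (not isolated), via hydroxy amide 5 (not isolated)
Conditions: s-BuLi, TMEDA, THF, −78 °C; then 3, BF3·OEt2, −78 °C; aq. NH4Cl; crude 5, p-TsOH·H2O (1.2 equiv), toluene, reflux
Reagents that add atoms: none
Why: Directed ortho-metalation should occur at C6, the only position flanked by the amide and a methoxy group; BF3-assisted SN2 opening of the epoxide at its CH2 terminus leaves the (R) carbinol centre untouched, and acid-mediated lactonisation (acyl substitution with loss of diethylamine, retention at the carbinol carbon) closes the dihydroisocoumarin with C3 as (R).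

Step 3
Reactants: 6 (3R)-3-(but-3-en-1-yl)-5,8-dimethoxyisochroman-1-one
Product: 7 (3R)-3-(but-3-en-1-yl)-5,8-dihydroxyisochroman-1-one
Conditions: BBr3 (3 equiv), CH2Cl2, −78 to 0 °C; then H2O
Reagents that add atoms: none
Why: Lewis acid-mediated aryl methyl ether cleavage (BBr3 demethylation) should remove both O-methyl groups, the peri 8-OMe being assisted by chelation to the lactone carbonyl, while the secondary lactone C–O bond and the terminal alkene survive at low temperature.

Step 4
Reactants: 7 (3R)-3-(but-3-en-1-yl)-5,8-dihydroxyisochroman-1-one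
Product: 8 (3R)-3-(but-3-en-1-yl)-5,8-bis(triisopropylsilyloxy)isochroman-1-one
Conditions: TIPSOTf (2.5 equiv), 2,6-lutidine, CH2Cl2, 0 °C to rt
Reagents that add atoms: triisopropylsilyl trifluoromethanesulfonate CC(C)[Si](C(C)C)(C(C)C)OS(=O)(=O)C(F)(F)F
Why: O-silylation of phenols with a silyl triflate should cap both hydroxyls, including the hydrogen-bonded 8-OH, as base-robust, fluoride-labile aryl TIPS ethers that prevent phenol acylation and phenoxide chemistry in the later active-ester and electrochemical steps.

Step 5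
Reactants: 8 (3R)-3-(but-3-en-1-yl)-5,8-bis(triisopropylsilyloxy)isochroman-1-one
Product: 11 3-[(3R)-1-oxo-5,8-bis(triisopropylsilyloxy)isochroman-3-yl]propanoic acid, via ozonide 9 (not isolated), via aldehyde 10 (not isolated)
Conditions: O3, CH2Cl2, −78 °C (Sudan Red 7B end point); PPh3, −78 °C to rt; crude 10, NaClO2, NaH2PO4, 2-methyl-2-butene, t-BuOH/H2O, rt
Reagents that add atoms: ozone [O-][O+]=O; sodium chlorite [Na+].[O-]Cl=O
Why: Ozonolysis with reductive work-up followed by Pinnick oxidation should shorten the butenyl chain by one carbon to the propanoic acid, the terminal alkene reacting with ozone far faster than the arene deactivated by the lactone carbonyl, and no stereocentre is epimerisable under these conditions.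

Step 6
Reactants: 11 3-[(3R)-1-oxo-5,8-bis(triisopropylsilyloxy)isochroman-3-yl]propanoic acid
Product: 12 1,3-dioxoisoindolin-2-yl 3-[(3R)-1-oxo-5,8-bis(triisopropylsilyloxy)isochroman-3-yl]propanoate
Conditions: N-hydroxyphthalimide, DIC, DMAP (cat.), CH2Cl2, rt
Reagents that add atoms: N-hydroxyphthalimide O=C1c2ccccc2C(=O)N1O
Why: Carbodiimide-mediated (Steglich-type) esterification with N-hydroxyphthalimide should give the redox-active ester, a stable compound that can be purified on silica.

Step 7
Reactants: 13 (R)-mevalonolactone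
Product: 16 (3R)-5-(tert-butyldimethylsilyloxy)-3-hydroxy-3-methylpentanoic acid, via potassium mevalonate 14 (not isolated), via bis-silylated mevalonate 15 (not isolated)
Conditions: KOH (1.05 equiv), H2O/MeOH, rt, then evaporation to dryness; TBSCl (2.3 equiv), imidazole, DMF, rt; K2CO3, MeOH/THF/H2O, rt; acidification to pH 4 (aq. KHSO4, 0 °C)
Reagents that add atoms: potassium hydroxide [K+].[OH-]; tert-butyldimethylsilyl chloride CC(C)(C)[Si](C)(C)Cl
Why: Saponification opens the lactone, TBSCl/imidazole silylates the carboxylate and the primary hydroxyl but not the tertiary one, and mild carbonate solvolysis cleaves only the labile silyl ester, so the 5-O-silyl acid should result with the quaternary (R) centre untouched and relactonisation blocked.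

Step 8
Reactants: 16 (3R)-5-(tert-butyldimethylsilyloxy)-3-hydroxy-3-methylpentanoic acid; 17 benzyl (3S)-3-hydroxybutanoate
Product: 18 benzyl (3S)-3-{[(3R)-5-(tert-butyldimethylsilyloxy)-3-hydroxy-3-methylpentanoyl]oxy}butanoate
Conditions: EDC·HCl, DMAP (cat.), CH2Cl2, 0 °C to rt
Reagents that add atoms: none
Why: Steglich esterification should acylate the secondary hydroxyl with retention (the carbinol C–O bond is not broken), the tertiary hydroxyl of 16 being too hindered to compete.

Step 9
Reactants: 18 benzyl (3S)-3-{[(3R)-5-(tert-butyldimethylsilyloxy)-3-hydroxy-3-methylpentanoyl]oxy}butanoate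
Product: 19 (3S)-3-{[(3R)-5-(tert-butyldimethylsilyloxy)-3-hydroxy-3-methylpentanoyl]oxy}butanoic acid
Conditions: H2 (1 atm), 10% Pd/C, EtOAc, rt
Reagents that add atoms: none
Why: Hydrogenolysis of the benzyl ester under neutral conditions should free the carboxylic acid without touching the silyl ether, the tertiary alcohol or the secondary ester.

Step 10
Reactants: 19 (3S)-3-{[(3R)-5-(tert-butyldimethylsilyloxy)-3-hydroxy-3-methylpentanoyl]oxy}butanoic acid
Product: 20 1,3-dioxoisoindolin-2-yl (3S)-3-{[(3R)-5-(tert-butyldimethylsilyloxy)-3-hydroxy-3-methylpentanoyl]oxy}butanoate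
Conditions: N-hydroxyphthalimide, DIC, CH2Cl2, 0 °C to rt, no amine base
Reagents that add atoms: N-hydroxyphthalimide O=C1c2ccccc2C(=O)N1O
Why: Carbodiimide esterification with N-hydroxyphthalimide should give the second redox-active ester, and leaving out amine base should suppress E1cB loss of the β-acyloxy group from the activated acid.

Step 11
Reactants: 12 1,3-dioxoisoindolin-2-yl 3-[(3R)-1-oxo-5,8-bis(triisopropylsilyloxy)isochroman-3-yl]propanoate; 20 1,3-dioxoisoindolin-2-yl (3S)-3-{[(3R)-5-(tert-butyldimethylsilyloxy)-3-hydroxy-3-methylpentanoyl]oxy}butanoate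
Product: 21 (2S)-5-[(3R)-1-oxo-5,8-bis(triisopropylsilyloxy)isochroman-3-yl]pentan-2-yl (3R)-5-(tert-butyldimethylsilyloxy)-3-hydroxy-3-methylpentanoate
Conditions: NiCl2·6H2O (20 mol%), 2,6-bis(pyrazol-1-yl)pyridine (20 mol%), AgNO3 (0.3 equiv), NMP, undivided cell, Mg anode, reticulated vitreous carbon cathode, constant current, rt; 20 in excess (3 equiv)
Reagents that add atoms: none
Why: Cathodic electron transfer, mediated by low-valent nickel on the silver-nanoparticle-coated cathode, should fragment each N-acyloxyphthalimide into phthalimide anion, CO2 and a primary alkyl radical, and the tridentate-ligated nickel captures the two radicals in turn and releases the new CH2–CH2 bond by reductive elimination, the magnesium anode supplying the electrons. The closest known reaction type is the nickel-electrocatalytic doubly decarboxylative C(sp3)–C(sp3) coupling of two redox-active esters, established for primary–primary pairs bearing β-oxygen substituents. No ring is closed and no stereocentre is created; C3 of the lactone and the acyloxy carbinol carbon lie one or two bonds away from the radical centres, not at them, so their configurations and that of the remote tertiary carbinol are carried through unchanged. The step needs cross- over homo-coupling, which for two primary radicals is statistical and is biased by using 20, the partner from the shorter sequence, in excess, the two symmetrical dimers differing enough in size and polarity to be removed by chromatography. It also needs chemoselective reduction of the two N–O esters beside a lactone, two alkyl esters, three silyl ethers and a free tertiary alcohol, which their far less negative reduction potential secures, and survival of the β-acyloxy group in the radical from 20, for which capture by nickel at room temperature should outrun 1,2-acyloxy shift and β-elimination.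

Step 12
Reactants: 21 (2S)-5-[(3R)-1-oxo-5,8-bis(triisopropylsilyloxy)isochroman-3-yl]pentan-2-yl (3R)-5-(tert-butyldimethylsilyloxy)-3-hydroxy-3-methylpentanoate
Product: 22 aspergimarin C, (2S)-5-[(3R)-5,8-dihydroxy-1-oxoisochroman-3-yl]pentan-2-yl (3R)-3,5-dihydroxy-3-methylpentanoate
Conditions: TBAF, AcOH (1:1, excess), THF, 0 °C to rt, argon
Reagents that add atoms: none
Why: Fluoride-mediated desilylation buffered with acetic acid should cleave both aryl TIPS ethers and the primary TBS ether in a near-neutral medium, so that the lactone, the secondary ester (whose liberated 5-hydroxy group could lactonise under base) and the hydroquinone (air-sensitive as its anion) are not endangered.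

Compound list
1 | 2,5-dimethoxybenzoyl chloride | COc1ccc(OC)c(C(=O)Cl)c1 | starting material
2 | N,N-diethyl-2,5-dimethoxybenzamide | CCN(CC)C(=O)c1cc(OC)ccc1OC | intermediate
3 | (R)-2-(but-3-en-1-yl)oxirane [(R)-1,2-epoxy-5-hexene] | C=CCC[C@@H]1CO1 | starting material
4 | [2-(diethylcarbamoyl)-3,6-dimethoxyphenyl]lithium | CCN(CC)C(=O)c1c([Li])c(OC)ccc1OC | intermediate
5 | N,N-diethyl-2-[(2R)-2-hydroxyhex-5-en-1-yl]-3,6-dimethoxybenzamide | C=CCC[C@@H](O)Cc1c(OC)ccc(OC)c1C(=O)N(CC)CC | intermediate
6 | (3R)-3-(but-3-en-1-yl)-5,8-dimethoxyisochroman-1-one | C=CCC[C@@H]1Cc2c(OC)ccc(OC)c2C(=O)O1 | intermediate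
7 | (3R)-3-(but-3-en-1-yl)-5,8-dihydroxyisochroman-1-one | C=CCC[C@@H]1Cc2c(O)ccc(O)c2C(=O)O1 | intermediate
8 | (3R)-3-(but-3-en-1-yl)-5,8-bis(triisopropylsilyloxy)isochroman-1-one | C=CCC[C@@H]1Cc2c(O[Si](C(C)C)(C(C)C)C(C)C)ccc(O[Si](C(C)C)(C(C)C)C(C)C)c2C(=O)O1 | intermediate
9 | (3R)-3-[2-(1,2,4-trioxolan-3-yl)ethyl]-5,8-bis(triisopropylsilyloxy)isochroman-1-one (ozonide, epimers at the trioxolane carbon) | O1OC(CC[C@@H]2Cc3c(O[Si](C(C)C)(C(C)C)C(C)C)ccc(O[Si](C(C)C)(C(C)C)C(C)C)c3C(=O)O2)OC1 | intermediate
10 | 3-[(3R)-1-oxo-5,8-bis(triisopropylsilyloxy)isochroman-3-yl]propanal | O=CCC[C@@H]1Cc2c(O[Si](C(C)C)(C(C)C)C(C)C)ccc(O[Si](C(C)C)(C(C)C)C(C)C)c2C(=O)O1 | intermediate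
11 | 3-[(3R)-1-oxo-5,8-bis(triisopropylsilyloxy)isochroman-3-yl]propanoic acid | OC(=O)CC[C@@H]1Cc2c(O[Si](C(C)C)(C(C)C)C(C)C)ccc(O[Si](C(C)C)(C(C)C)C(C)C)c2C(=O)O1 | intermediate
12 | 1,3-dioxoisoindolin-2-yl 3-[(3R)-1-oxo-5,8-bis(triisopropylsilyloxy)isochroman-3-yl]propanoate | O=C(CC[C@@H]1Cc2c(O[Si](C(C)C)(C(C)C)C(C)C)ccc(O[Si](C(C)C)(C(C)C)C(C)C)c2C(=O)O1)ON1C(=O)c2ccccc2C1=O | intermediate
13 | (R)-mevalonolactone [(4R)-4-hydroxy-4-methyltetrahydro-2H-pyran-2-one] | C[C@@]1(O)CCOC(=O)C1 | starting material
14 | potassium (3R)-3,5-dihydroxy-3-methylpentanoate | C[C@@](O)(CCO)CC(=O)[O-].[K+] | intermediate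
15 | tert-butyldimethylsilyl (3R)-5-(tert-butyldimethylsilyloxy)-3-hydroxy-3-methylpentanoate | C[C@@](O)(CCO[Si](C)(C)C(C)(C)C)CC(=O)O[Si](C)(C)C(C)(C)C | intermediate
16 | (3R)-5-(tert-butyldimethylsilyloxy)-3-hydroxy-3-methylpentanoic acid | C[C@@](O)(CCO[Si](C)(C)C(C)(C)C)CC(=O)O | intermediate
17 | benzyl (3S)-3-hydroxybutanoate | C[C@@H](CC(=O)OCc1ccccc1)O | starting material
18 | benzyl (3S)-3-{[(3R)-5-(tert-butyldimethylsilyloxy)-3-hydroxy-3-methylpentanoyl]oxy}butanoate | C[C@@H](CC(=O)OCc1ccccc1)OC(=O)C[C@](C)(O)CCO[Si](C)(C)C(C)(C)C | intermediate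
19 | (3S)-3-{[(3R)-5-(tert-butyldimethylsilyloxy)-3-hydroxy-3-methylpentanoyl]oxy}butanoic acid | C[C@@H](CC(=O)O)OC(=O)C[C@](C)(O)CCO[Si](C)(C)C(C)(C)C | intermediate
20 | 1,3-dioxoisoindolin-2-yl (3S)-3-{[(3R)-5-(tert-butyldimethylsilyloxy)-3-hydroxy-3-methylpentanoyl]oxy}butanoate | C[C@@H](CC(=O)ON1C(=O)c2ccccc2C1=O)OC(=O)C[C@](C)(O)CCO[Si](C)(C)C(C)(C)C | intermediate
21 | (2S)-5-[(3R)-1-oxo-5,8-bis(triisopropylsilyloxy)isochroman-3-yl]pentan-2-yl (3R)-5-(tert-butyldimethylsilyloxy)-3-hydroxy-3-methylpentanoate | C[C@@H](CCC[C@@H]1Cc2c(O[Si](C(C)C)(C(C)C)C(C)C)ccc(O[Si](C(C)C)(C(C)C)C(C)C)c2C(=O)O1)OC(=O)C[C@](C)(O)CCO[Si](C)(C)C(C)(C)C | intermediate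
22 | aspergimarin C, (2S)-5-[(3R)-5,8-dihydroxy-1-oxoisochroman-3-yl]pentan-2-yl (3R)-3,5-dihydroxy-3-methylpentanoate | C[C@@H](CCC[C@@H]1Cc2c(O)ccc(O)c2C(=O)O1)OC(=O)C[C@](C)(O)CCO | target

Total step count: 12
Longest linear sequence: 8 steps (steps 1, 2, 3, 4, 5, 6, 11, 12)

Steps most likely to fail

1. Step 11 (key coupling). The limiting ester 12 may be consumed by statistical homodimerisation or hydrodecarboxylation, or the alkylnickel derived from 20 may lose its carboxylate by β-elimination. The fallback makes the same CH2–CH2 bond first as an alkene by olefin cross-metathesis and then saturates it. Setting out from amide 2, lithiation to 4, BF3-promoted opening of commercial (R)-2-allyloxirane and acid lactonisation as in step 2 would give, through N,N-diethyl-2-[(2R)-2-hydroxypent-4-en-1-yl]-3,6-dimethoxybenzamide F1, the lactone (3R)-3-allyl-5,8-dimethoxyisochroman-1-one F2. BBr3 would then give (3R)-3-allyl-5,8-dihydroxyisochroman-1-one F3, and TIPSOTf/2,6-lutidine would give (3R)-3-allyl-5,8-bis(triisopropylsilyloxy)isochroman-1-one F4. Acid 16 would be esterified (EDC, DMAP) with commercial (S)-but-3-en-2-ol to (2S)-but-3-en-2-yl (3R)-5-(tert-butyldimethylsilyloxy)-3-hydroxy-3-methylpentanoate F5. Cross-metathesis of F4 with F5 (second-generation Hoveyda–Grubbs catalyst, CH2Cl2, 40 °C) should give the E-alkene (2S,3E)-5-[(3R)-1-oxo-5,8-bis(triisopropylsilyloxy)isochroman-3-yl]pent-3-en-2-yl (3R)-5-(tert-butyldimethylsilyloxy)-3-hydroxy-3-methylpentanoate F6. Homogeneous hydrogenation (H2, Wilkinson's catalyst, chosen to avoid allylic C–O hydrogenolysis) would return to the route at 21.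

2. Step 2 (ortho-metalation, epoxide opening, lactonisation). The hindered aryllithium 4 may open the epoxide sluggishly or add to a second amide molecule, and BF3 may divert the epoxide by rearrangement. The fallback changes the nucleophile to a copper-catalysed aryl Grignard reagent reached by halogen–magnesium exchange. Setting out from amide 2, lithiation to 4 and quenching with iodine would give N,N-diethyl-2-iodo-3,6-dimethoxybenzamide F7. Iodine–magnesium exchange (i-PrMgCl·LiCl, THF, −20 °C) would give [2-(diethylcarbamoyl)-3,6-dimethoxyphenyl]magnesium chloride F8, and its CuI-catalysed SN2 opening of epoxide 3 at the terminal carbon returns to the route at hydroxy amide 5, which is lactonised to 6 as in step 2.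

3. Step 8 (esterification). Activation of the β-hydroxy acid 16 may lead to β-lactone formation or self-condensation, and coupling at its neopentyl-type carboxyl may be slow. The fallback reverses the polarity of the esterification. Setting out from acid 16 and commercial benzyl (3R)-3-hydroxybutanoate (the enantiomer of 17), a Mitsunobu reaction (PPh3, DIAD, toluene, 0 °C) uses 16 only as the nucleophile and activates the alcohol. It should give ester 18 directly, with inversion at the carbinol carbon, and rejoins the route there.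

Further compounds
F1 | step 11 | N,N-diethyl-2-[(2R)-2-hydroxypent-4-en-1-yl]-3,6-dimethoxybenzamide | C=CC[C@@H](O)Cc1c(OC)ccc(OC)c1C(=O)N(CC)CC
F2 | step 11 | (3R)-3-allyl-5,8-dimethoxyisochroman-1-one | C=CC[C@@H]1Cc2c(OC)ccc(OC)c2C(=O)O1
F3 | step 11 | (3R)-3-allyl-5,8-dihydroxyisochroman-1-one | C=CC[C@@H]1Cc2c(O)ccc(O)c2C(=O)O1
F4 | step 11 | (3R)-3-allyl-5,8-bis(triisopropylsilyloxy)isochroman-1-one | C=CC[C@@H]1Cc2c(O[Si](C(C)C)(C(C)C)C(C)C)ccc(O[Si](C(C)C)(C(C)C)C(C)C)c2C(=O)O1
F5 | step 11 | (2S)-but-3-en-2-yl (3R)-5-(tert-butyldimethylsilyloxy)-3-hydroxy-3-methylpentanoate | C[C@@H](C=C)OC(=O)C[C@](C)(O)CCO[Si](C)(C)C(C)(C)C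
F6 | step 11 | (2S,3E)-5-[(3R)-1-oxo-5,8-bis(triisopropylsilyloxy)isochroman-3-yl]pent-3-en-2-yl (3R)-5-(tert-butyldimethylsilyloxy)-3-hydroxy-3-methylpentanoate | C[C@@H](/C=C/C[C@@H]1Cc2c(O[Si](C(C)C)(C(C)C)C(C)C)ccc(O[Si](C(C)C)(C(C)C)C(C)C)c2C(=O)O1)OC(=O)C[C@](C)(O)CCO[Si](C)(C)C(C)(C)C
F7 | step 2 | N,N-diethyl-2-iodo-3,6-dimethoxybenzamide | CCN(CC)C(=O)c1c(I)c(OC)ccc1OC
F8 | step 2 | [2-(diethylcarbamoyl)-3,6-dimethoxyphenyl]magnesium chloride | CCN(CC)C(=O)c1c([Mg]Cl)c(OC)ccc1OC
F0 | step 8 | none | none
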